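## Retrosynthetic overview

1. The target is a 6-alkylated (2R,3R)-dihydroflavonol; the last operation removes four methoxymethyl (MOM) ethers and one triethylsilyl ether.
2. Ring C is the only ring made and is closed last through its C4–C3 bond. A chiral triazolylidene-catalysed intramolecular crossed benzoin of an open dialdehyde, run as a dynamic kinetic resolution, should give the C4 ketone, the C3 carbinol and both stereocentres in one operation. The ring A formyl carbon becomes C4 and the O1–C2H(ring B)–CHO arm supplies C3.
3. Enabling feature: C4(=O)–C3H(OH) of ring C is an α-ketol (a benzoin retron) whose carbonyl sits on ring A. C2 carries O1 and ring B, so in the open dialdehyde C2–H is α to the acceptor aldehyde, acidic and configurationally mobile.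
4. The dialdehyde comes from O-alkylation of a ring A salicylaldehyde with a ring B α-bromo arylacetate, then reduction and double oxidation.
5. The salicylaldehyde comes from resorcinol bis-MOM ether by directed lithiation/allylation (bromide from geranyl acetate by selective oxymercuration), sterically controlled C–H borylation/oxidation and ortho-formylation.

Key step: step 13

Assumption: one enantiomer of the cis-aminoindanol-derived triazolium salt is taken to give the (2R,3R) product; the two are equally available, and the sense of induction is to be established on the first run. Compounds 16–19 are racemic at a centre that is equilibrated in step 13.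

## Route

Step 1
Reactants: 1 geranyl acetate
Product: 3 (2E)-7-hydroxy-3,7-dimethyloct-2-en-1-yl acetate, via organomercurial acetate 2 (not isolated)
Conditions: Hg(OAc)2, THF/H2O (1:1), 0 °C to rt; then NaBH4, aq NaOH, 0 °C
Reagents that add atoms: water, O
Why: Markovnikov oxymercuration–demercuration should hydrate the distal 6,7-alkene selectively, because the 2,3-alkene is deactivated by the allylic acetate, and it leaves the 2E geometry untouched.

Step 2
Reactants: 3 (2E)-7-hydroxy-3,7-dimethyloct-2-en-1-yl acetate
Product: 4 (2E)-3,7-dimethyl-7-(triethylsilyloxy)oct-2-en-1-yl acetate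
Conditions: Et3SiOTf, 2,6-lutidine, CH2Cl2, −78 to 0 °C
Reagents that add atoms: triethylsilyl triflate, CC[Si](CC)(CC)OS(=O)(=O)C(F)(F)F
Why: Silyl triflate silylation is the standard way to protect a hindered tertiary alcohol, which must be masked before the aryllithium chemistry of step 5.

Step 3
Reactants: 4 (2E)-3,7-dimethyl-7-(triethylsilyloxy)oct-2-en-1-yl acetate
Product: 5 (2E)-3,7-dimethyl-7-(triethylsilyloxy)oct-2-en-1-ol
Conditions: K2CO3 (cat.), MeOH, rt
Reagents that add atoms: none
Why: Base-catalysed transesterification should remove the acetate while the tertiary triethylsilyl ether is inert to carbonate in methanol.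

Step 4
Reactants: 5 (2E)-3,7-dimethyl-7-(triethylsilyloxy)oct-2-en-1-ol
Product: 6 (2E)-1-bromo-3,7-dimethyl-7-(triethylsilyloxy)oct-2-ene
Conditions: CBr4, PPh3, CH2Cl2, −20 to 0 °C; used at once
Reagents that add atoms: carbon tetrabromide, BrC(Br)(Br)Br
Why: The Appel reaction should convert the primary allylic alcohol to the bromide under neutral conditions by SN2 displacement, keeping the E alkene and the silyl ether.

Step 5
Reactants: 7 1,3-bis(methoxymethoxy)benzene; 6 (2E)-1-bromo-3,7-dimethyl-7-(triethylsilyloxy)oct-2-ene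
Product: 9 2-[(2E)-3,7-dimethyl-7-(triethylsilyloxy)oct-2-en-1-yl]-1,3-bis(methoxymethoxy)benzene, via aryllithium 8 (not isolated)
Conditions: n-BuLi, THF, 0 °C to rt; CuI (10 mol%), −40 °C; then 6, −40 °C to rt
Reagents that add atoms: none
Why: Directed ortho-metalation occurs at C2 between the two coordinating MOM ethers, and copper-mediated SN2 allylation at the primary carbon of 6 should give the linear E-allyl arene.

Step 6
Reactants: 9 2-[(2E)-3,7-dimethyl-7-(triethylsilyloxy)oct-2-en-1-yl]-1,3-bis(methoxymethoxy)benzene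
Product: 11 4-[(2E)-3,7-dimethyl-7-(triethylsilyloxy)oct-2-en-1-yl]-3,5-bis(methoxymethoxy)phenol, via arylboronate 10 (not isolated)
Conditions: [Ir(OMe)(cod)]2 (1.5 mol%), 4,4′-di-tert-butyl-2,2′-bipyridine (3 mol%), B2pin2 (1.0 equiv), THF, 60 °C; then 30% H2O2, aq NaOH, THF, 0 °C
Reagents that add atoms: hydrogen peroxide, OO
Why: Iridium-catalysed aromatic C–H borylation is sterically controlled and should occur only at C5, the one ring C–H with no ortho substituent, and basic peroxide oxidation of the C–B bond then gives the phenol without touching the trisubstituted alkene.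

Step 7
Reactants: 11 4-[(2E)-3,7-dimethyl-7-(triethylsilyloxy)oct-2-en-1-yl]-3,5-bis(methoxymethoxy)phenol
Product: 12 6-hydroxy-2,4-bis(methoxymethoxy)-3-[(2E)-3,7-dimethyl-7-(triethylsilyloxy)oct-2-en-1-yl]benzaldehyde
Conditions: MgCl2, Et3N, (CH2O)n, MeCN, reflux
Reagents that add atoms: formaldehyde (as paraformaldehyde), C=O
Why: Magnesium-mediated ortho-formylation of phenols (Casnati–Skattebøl) is ortho-specific, and the two ortho positions of 11 are equivalent, so a single salicylaldehyde should form whose free hydroxyl is the future O1.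

Step 8
Reactants: 13 methyl (3,4-dihydroxyphenyl)acetate
Product: 14 methyl [3,4-bis(methoxymethoxy)phenyl]acetate
Conditions: MOMCl, i-Pr2NEt, CH2Cl2, 0 °C to rt
Reagents that add atoms: chloromethyl methyl ether, COCCl
Why: Standard acetal protection of the catechol gives ring B the same protecting group as ring A, so one final operation frees all phenols.

Step 9
Reactants: 14 methyl [3,4-bis(methoxymethoxy)phenyl]acetate
Product: 16 racemic methyl bromo[3,4-bis(methoxymethoxy)phenyl]acetate, via lithium enolate 15 (not isolated)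
Conditions: LiN(SiMe3)2, THF, −78 °C; then NBS, −78 °C; used at once
Reagents that add atoms: N-bromosuccinimide, O=C1CCC(=O)N1Br
Why: Electrophilic bromination of the ester enolate puts bromine at the benzylic α-carbon without ring bromination, and the racemic centre is inconsequential because it is equilibrated in step 13.

Step 10
Reactants: 12 6-hydroxy-2,4-bis(methoxymethoxy)-3-[(2E)-3,7-dimethyl-7-(triethylsilyloxy)oct-2-en-1-yl]benzaldehyde; 16 racemic methyl bromo[3,4-bis(methoxymethoxy)phenyl]acetate
Product: 17 racemic methyl 2-[3,4-bis(methoxymethoxy)phenyl]-2-{2-formyl-3,5-bis(methoxymethoxy)-4-[(2E)-3,7-dimethyl-7-(triethylsilyloxy)oct-2-en-1-yl]phenoxy}acetate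
Conditions: K2CO3, DMF, 0 °C to rt
Reagents that add atoms: none
Why: Williamson etherification of the salicylaldehyde phenoxide with the activated benzylic α-bromo ester should form the O1–C2 bond, and the mild base and low temperature disfavour aldol closure onto the aldehyde.

Step 11
Reactants: 17 racemic ester aldehyde
Product: 18 racemic 2-[3,4-bis(methoxymethoxy)phenyl]-2-{2-(hydroxymethyl)-3,5-bis(methoxymethoxy)-4-[(2E)-3,7-dimethyl-7-(triethylsilyloxy)oct-2-en-1-yl]phenoxy}ethan-1-ol
Conditions: i-Bu2AlH (5 equiv), CH2Cl2, −78 to 0 °C; Rochelle salt work-up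
Reagents that add atoms: none
Why: Hydride reduction of both the ester and the aldehyde to primary alcohols brings the two future carbonyl carbons to one oxidation level, so they can be raised together without chemoselectivity problems.

Step 12
Reactants: 18 racemic diol
Product: 19 racemic 2-[3,4-bis(methoxymethoxy)phenyl]-2-{2-formyl-3,5-bis(methoxymethoxy)-4-[(2E)-3,7-dimethyl-7-(triethylsilyloxy)oct-2-en-1-yl]phenoxy}acetaldehyde
Conditions: Dess–Martin periodinane (2.5 equiv), NaHCO3, CH2Cl2, 0 °C to rt; crude product used at once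
Reagents that add atoms: none
Why: Buffered Dess–Martin oxidation should take both primary alcohols to aldehydes under non-basic conditions without over-oxidation or harm to the alkene, acetals and silyl ether.

Step 13
Reactants: 19 racemic dialdehyde
Product: 21 (2R,3R)-2-[3,4-bis(methoxymethoxy)phenyl]-3-hydroxy-5,7-bis(methoxymethoxy)-6-[(2E)-3,7-dimethyl-7-(triethylsilyloxy)oct-2-en-1-yl]chroman-4-one, via Breslow enaminol 20 (not isolated)
Conditions: cis-2-(pentafluorophenyl)-5a,10b-dihydro-4H,6H-indeno[2,1-b][1,2,4]triazolo[4,3-d][1,4]oxazin-2-ium tetrafluoroborate, C18H11BF9N3O (15 mol%, of the handedness that delivers the 2R,3R product), i-Pr2NEt (50 mol%), toluene (0.02 M), 4 Å molecular sieves, argon, rt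
Reagents that add atoms: none
Why: Proposed new method: the carbene freed from the triazolium salt adds to the non-enolisable ring A aldehyde of 19 and proton transfer gives enaminol 20, whose nucleophilic carbon (future C4) adds to the pendant aldehyde (future C3), after which proton transfer and loss of the carbene release the C4 ketone. The closest known reaction type is the chiral triazolium-carbene-catalysed intramolecular crossed benzoin of 2-(2-oxoalkoxy)benzaldehydes to 3-hydroxychroman-4-ones, here extended to an aldehyde acceptor and run as a dynamic kinetic resolution. Ring C closes by 6-exo-trig attack of the enaminol carbon on the aldehyde carbonyl through a chair-like transition state with ring B on C2 pseudo-equatorial. C3 is set by the catalyst, whose aminoindanol backbone shields one face of the enaminol so that the aldehyde, hydrogen-bonded to the enaminol hydroxyl, presents one carbonyl face. C2 is set by dynamic kinetic resolution: its hydrogen in 19 is α to the acceptor aldehyde and flanked by ring B and the aryloxy oxygen, so the enantiomers of 19 should interconvert through the enol under the amine faster than they cyclise, and only the enantiomer that keeps ring B pseudo-equatorial and trans to the forming C3 alkoxide in the catalyst-preferred arrangement closes quickly. The step needs donor/acceptor chemoselectivity, secured because the α,α-disubstituted, enolising aliphatic aldehyde is the poorer carbene acceptor and any transposed 4-hydroxy-3-ketone can revert by retro-benzoin to the conjugated aryl ketone, and it needs 2,3-trans selectivity, which the equatorial preference and base-mediated equilibration at C3 both favour.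

Step 14
Reactants: 21 protected (2R,3R)-dihydroflavonol
Product: 22 (2R,3R)-2-(3,4-dihydroxyphenyl)-3,5,7-trihydroxy-6-[(2E)-7-hydroxy-3,7-dimethyloct-2-en-1-yl]chroman-4-one (target)
Conditions: HCl (2 M), MeOH/THF (3:1), 35–40 °C
Reagents that add atoms: none
Why: Acid-catalysed methanolysis should cleave the four aryl MOM acetals and the triethylsilyl ether in one operation, and the trans-dihydroflavonol stereocentres and the E alkene should survive dilute acid at this temperature.

## Compound list

1 | geranyl acetate, (2E)-3,7-dimethylocta-2,6-dien-1-yl acetate | CC(=O)OC/C=C(\C)CCC=C(C)C | starting material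
2 | (2E)-6-(acetoxymercurio)-7-hydroxy-3,7-dimethyloct-2-en-1-yl acetate (racemic at C6) | CC(=O)OC/C=C(\C)CCC([Hg]OC(C)=O)C(C)(C)O | intermediate
3 | (2E)-7-hydroxy-3,7-dimethyloct-2-en-1-yl acetate | CC(=O)OC/C=C(\C)CCCC(C)(C)O | intermediate
4 | (2E)-3,7-dimethyl-7-(triethylsilyloxy)oct-2-en-1-yl acetate | CC(=O)OC/C=C(\C)CCCC(C)(C)O[Si](CC)(CC)CC | intermediate
5 | (2E)-3,7-dimethyl-7-(triethylsilyloxy)oct-2-en-1-ol | OC/C=C(\C)CCCC(C)(C)O[Si](CC)(CC)CC | intermediate
6 | (2E)-1-bromo-3,7-dimethyl-7-(triethylsilyloxy)oct-2-ene | BrC/C=C(\C)CCCC(C)(C)O[Si](CC)(CC)CC | intermediate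
7 | 1,3-bis(methoxymethoxy)benzene | COCOc1cccc(OCOC)c1 | starting material
8 | 2-lithio-1,3-bis(methoxymethoxy)benzene | COCOc1cccc(OCOC)c1[Li] | intermediate
9 | 2-[(2E)-3,7-dimethyl-7-(triethylsilyloxy)oct-2-en-1-yl]-1,3-bis(methoxymethoxy)benzene | COCOc1cccc(OCOC)c1C/C=C(\C)CCCC(C)(C)O[Si](CC)(CC)CC | intermediate
10 | pinacol boronate of 9 at C5 (para to the side chain) | COCOc1cc(B2OC(C)(C)C(C)(C)O2)cc(OCOC)c1C/C=C(\C)CCCC(C)(C)O[Si](CC)(CC)CC | intermediate
11 | 4-[(2E)-3,7-dimethyl-7-(triethylsilyloxy)oct-2-en-1-yl]-3,5-bis(methoxymethoxy)phenol | COCOc1cc(O)cc(OCOC)c1C/C=C(\C)CCCC(C)(C)O[Si](CC)(CC)CC | intermediate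
12 | 6-hydroxy-2,4-bis(methoxymethoxy)-3-[(2E)-3,7-dimethyl-7-(triethylsilyloxy)oct-2-en-1-yl]benzaldehyde | O=Cc1c(O)cc(OCOC)c(C/C=C(\C)CCCC(C)(C)O[Si](CC)(CC)CC)c1OCOC | intermediate
13 | methyl (3,4-dihydroxyphenyl)acetate | COC(=O)Cc1ccc(O)c(O)c1 | starting material
14 | methyl [3,4-bis(methoxymethoxy)phenyl]acetate | COC(=O)Cc1ccc(OCOC)c(OCOC)c1 | intermediate
15 | lithium enolate of 14 (geometry not defined) | COC(O[Li])=Cc1ccc(OCOC)c(OCOC)c1 | intermediate
16 | methyl bromo[3,4-bis(methoxymethoxy)phenyl]acetate (racemic) | COC(=O)C(Br)c1ccc(OCOC)c(OCOC)c1 | intermediate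
17 | methyl 2-[3,4-bis(methoxymethoxy)phenyl]-2-{2-formyl-3,5-bis(methoxymethoxy)-4-[(2E)-3,7-dimethyl-7-(triethylsilyloxy)oct-2-en-1-yl]phenoxy}acetate (racemic) | COC(=O)C(Oc1cc(OCOC)c(C/C=C(\C)CCCC(C)(C)O[Si](CC)(CC)CC)c(OCOC)c1C=O)c1ccc(OCOC)c(OCOC)c1 | intermediate
18 | 2-[3,4-bis(methoxymethoxy)phenyl]-2-{2-(hydroxymethyl)-3,5-bis(methoxymethoxy)-4-[(2E)-3,7-dimethyl-7-(triethylsilyloxy)oct-2-en-1-yl]phenoxy}ethan-1-ol (racemic) | OCC(Oc1cc(OCOC)c(C/C=C(\C)CCCC(C)(C)O[Si](CC)(CC)CC)c(OCOC)c1CO)c1ccc(OCOC)c(OCOC)c1 | intermediate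
19 | 2-[3,4-bis(methoxymethoxy)phenyl]-2-{2-formyl-3,5-bis(methoxymethoxy)-4-[(2E)-3,7-dimethyl-7-(triethylsilyloxy)oct-2-en-1-yl]phenoxy}acetaldehyde (racemic, configurationally labile) | O=CC(Oc1cc(OCOC)c(C/C=C(\C)CCCC(C)(C)O[Si](CC)(CC)CC)c(OCOC)c1C=O)c1ccc(OCOC)c(OCOC)c1 | intermediate
20 | Breslow enaminol from the ring A aldehyde of 19 and the cis-fused triazolylidene (enaminol geometry and α-centre not defined; the structure does not show the hand of the catalyst) | O=CC(Oc1cc(OCOC)c(C/C=C(\C)CCCC(C)(C)O[Si](CC)(CC)CC)c(OCOC)c1C(O)=C1N2C3c4ccccc4CC3OCC2=NN1c1c(F)c(F)c(F)c(F)c1F)c1ccc(OCOC)c(OCOC)c1 | intermediate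
21 | (2R,3R)-2-[3,4-bis(methoxymethoxy)phenyl]-3-hydroxy-5,7-bis(methoxymethoxy)-6-[(2E)-3,7-dimethyl-7-(triethylsilyloxy)oct-2-en-1-yl]chroman-4-one | C/C(=C\Cc1c(OCOC)cc2c(c1OCOC)C(=O)[C@H](O)[C@@H](c1ccc(OCOC)c(OCOC)c1)O2)CCCC(C)(C)O[Si](CC)(CC)CC | intermediate
22 | (2R,3R)-2-(3,4-dihydroxyphenyl)-3,5,7-trihydroxy-6-[(2E)-7-hydroxy-3,7-dimethyloct-2-en-1-yl]chroman-4-one | C/C(=C\Cc1c(O)cc2c(c1O)C(=O)[C@H](O)[C@@H](c1ccc(O)c(O)c1)O2)CCCC(C)(C)O | target

## Step count and risks

Total step count: 14. Longest linear sequence: 12 steps (steps 1–7 and 10–14, from geranyl acetate); steps 8–9 form the ring B branch.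

Steps most likely to fail:

1. Step 13 (proposed new method). Enaminol formation at the doubly ortho-oxygenated, electron-rich ring A aldehyde may be slow, so that enolate aldol closure onto that aldehyde or oligomerisation consumes the dialdehyde. Carbene addition may also occur at the aliphatic aldehyde, or racemisation may not outpace cyclisation, eroding enantio- and diastereoselection. The fallback uses known chemistry and still closes ring C at C4–C3. It sets out from 19: SmI2 and t-BuOH in THF at −78 °C should effect ketyl–carbonyl pinacol cyclisation to the racemic 2,3-trans-3,4-cis flavan-3,4-diol F1. Activated MnO2 in CH2Cl2 should then oxidise only the benzylic C4 carbinol, followed by Et3N to equilibrate C3 to trans, giving the racemic trans ketol F2. Preparative chromatography on a chiral stationary phase separates the enantiomers, and the route is rejoined at 21.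

2. Step 14. Acid may promote cyclisation of the 5- or 7-hydroxyl onto the protonated side-chain alkene (chroman formation) or ionisation of the tertiary alcohol before all four acetals are cleaved. The fallback sets out from 21 and avoids protic acid: TMSOTf and 2,2′-bipyridyl in MeCN at 0 °C, then water, should convert the aryl MOM ethers through aryl silyl ethers into the tetraphenol triethylsilyl ether F3. Et3N·3HF in THF at rt then removes the silyl group, arriving at 22.

3. Step 10. The acidic α-hydrogen of the product may add to the neighbouring aldehyde under the basic conditions (aldol closure to a dihydrobenzofuranol), and the labile benzylic bromide may solvolyse or eliminate before etherification. The fallback forms the same ether without base. It sets out from 14: diazo transfer with p-acetamidobenzenesulfonyl azide and DBU in MeCN should give methyl diazo[3,4-bis(methoxymethoxy)phenyl]acetate F4. Rh2(OAc)4-catalysed carbenoid O–H insertion into the phenol of 12 (CH2Cl2, slow addition, rt) then comes back to the route at 17.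

Further compounds
F1 | step 13 | racemic (2R*,3S*,4S*)-2-[3,4-bis(methoxymethoxy)phenyl]-5,7-bis(methoxymethoxy)-6-[(2E)-3,7-dimethyl-7-(triethylsilyloxy)oct-2-en-1-yl]chroman-3,4-diol (both enantiomers written) | C/C(=C\Cc1c(OCOC)cc2c(c1OCOC)[C@H](O)[C@H](O)[C@@H](c1ccc(OCOC)c(OCOC)c1)O2)CCCC(C)(C)O[Si](CC)(CC)CC.C/C(=C\Cc1c(OCOC)cc2c(c1OCOC)[C@@H](O)[C@@H](O)[C@H](c1ccc(OCOC)c(OCOC)c1)O2)CCCC(C)(C)O[Si](CC)(CC)CC
F2 | step 13 | racemic trans ketol, the racemate of 21 (both enantiomers written) | C/C(=C\Cc1c(OCOC)cc2c(c1OCOC)C(=O)[C@H](O)[C@@H](c1ccc(OCOC)c(OCOC)c1)O2)CCCC(C)(C)O[Si](CC)(CC)CC.C/C(=C\Cc1c(OCOC)cc2c(c1OCOC)C(=O)[C@@H](O)[C@H](c1ccc(OCOC)c(OCOC)c1)O2)CCCC(C)(C)O[Si](CC)(CC)CC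
F3 | step 14 | (2R,3R)-2-(3,4-dihydroxyphenyl)-3,5,7-trihydroxy-6-[(2E)-3,7-dimethyl-7-(triethylsilyloxy)oct-2-en-1-yl]chroman-4-one | C/C(=C\Cc1c(O)cc2c(c1O)C(=O)[C@H](O)[C@@H](c1ccc(O)c(O)c1)O2)CCCC(C)(C)O[Si](CC)(CC)CC
F4 | step 10 | methyl diazo[3,4-bis(methoxymethoxy)phenyl]acetate | COC(=O)C(=[N+]=[N-])c1ccc(OCOC)c(OCOC)c1
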